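You charge X and want it kept as X.Z and G, so the amount to follow is the fraction of the charge that has reacted once and not twice.

X 0.050 M; E 15 mM (held); time 25 min

    E ⇌ Z, rate k1*(csat - [Z]) (k1 = 0.022 s⁻¹, csat = 15 mM)
    X + Z → X.Z (k2 = 0.070 L mol⁻¹ s⁻¹)
    Z + X.Z → Z.X.Z (k3 = 0.054 L mol⁻¹ s⁻¹)
    Z + X.Z → J (k4 = 0.042 L mol⁻¹ s⁻¹)
    G ⇌ X.Z, rate k5*(cs5 - [X.Z]) while solid is left; crystals form when [X.Z] > cs5 (cs5 = 1.4 mM, k5 = 0.015 s⁻¹)

- what is said of X.Z includes G
- G is a solid; its amount is given per volume of the solution
- at the start none of Z is dissolved
- run time (flask): 25 min

- south: doubling the dissolution coefficient of step 5, all else as stated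
- west: doubling the solubility in step 5, all else as stated
- north-east: doubling the transfer coefficient of step 1, all else as stated
- south-east: doubling the saturation concentration of E, all else as stated

- amount of X.Z and G together at 25 min, in percent of the X charged
- the change that raises the amount of X.Z and G together at 25 min, in percent of the X charged most ("none" if none brings more than 2 percentage points) (south / west / north-east / south-east / none)
- amount of X.Z and G together at 25 min, in percent of the X charged, after north-east

Set this flask beside north-east, where the gas transfer coefficient is doubled. Z enters with a time constant of 45.5 s, and the charge of X consumes it with one of 286 s. Transfer is quicker, so I take Z at a steady fraction of saturation, reckoned with X at its charge: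

this flask 86.3%; north-east 92.6%

With Z held at that fraction, X falls as a pseudo-first-order lag, so you count how many of its time constants fit into the run:

this flask 1.36; north-east 1.46

This turn count, run time over the time constant of X under standing Z, leaves e to its negative as X. In this flask I therefore reckon the reacted fraction at 74.3%.

Z also attacks dissolved X.Z, not G, with selectivity factor 1.37. I take the dissolved share as the solubility plus the inflow held during the crystal lag of 66.7 s:

dissolved 6.10%; lost 11.4%

y = 62.9%; yb = 64.3%

By my reckoning north-east reacts more X and also loses more. Doubling saturation doubles the turn count, so I choose south-east.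

The forecast gave 64.5%, 66% and south-east, and its y stands above mine. On north-east it says: “Doubling the transfer coefficient gains under 2 points because transfer is not limiting”.

The simulation gives 64.7%, 66.0% and south-east, which gains 6.9 percentage points; north-east gains 1.3 points.

The turn count of 1.36 leaves 25.7% of the charge as X, and this flask holds 24.8% at 25.0 min. In the neighbour read at 1.0 h, the count grows with the time to 3.26, which leaves 3.83% as X. That neighbour holds 2.88% as X, 11.3% as Z.X.Z and 77.1% as X.Z and G together.

Its constants are assumed; the rest is arithmetic.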